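**Plan**
Retrosynthetic cuts, in order: (a) the bond from the quaternary ring carbon C6 to the prenyl CH2; (b) the bond from the bridging CH2 to the phloroglucinol carbon; (c) the C–CH3 bond at the carbinol carbon; (d) the cyclopentane bond between the isopropenyl-bearing CH and the adjacent ring CH2.
Enabling feature: the five ring carbons read CH2–CH2–C(OH)(CH3)–CH(CH2–)–CH(isopropenyl). Two bare methylenes on one side of the oxygenated carbon and two substituted methines on the other are the footprint of a divinyl ketone. Its C=O sits at the carbinol carbon, the bare vinyl arm can carry a sacrificial silyl group, and the other arm holds CH2O at its α-carbon and isopropenyl at its β-carbon.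
Forward order: three steps (phosphonate alkylation, olefination of methacrolein, vinyllithium acylation) give an achiral acyclic trienone, and its 4π closure makes the only ring that has to be built. The six-membered ring is bought as 2-methylphloroglucinol, joined through the CH2 bridge and dearomatised last.
Stereochemistry: the isopropenyl CH comes from the catalyst-imposed sense of conrotation on a geometrically pure 4E alkene, the neighbouring CH from equilibration to trans, the carbinol carbon from methyl delivery anti to the adjacent side chain, and C6 from a chiral palladium catalyst.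

Key step: step 4

Assumption: 21 is treated as the enol tautomer drawn in the target SMILES (the descriptor 6R refers to it), and the antipode used for each chiral catalyst in steps 4 and 12 is the one that gives the configuration shown, both antipodes being available.

**Step 1**
Reactants: 1 diethyl {2-[methoxy(methyl)amino]-2-oxoethyl}phosphonate; 2 (triisopropylsiloxy)methyl chloride (TOM chloride)
Product: 3 diethyl {1-[methoxy(methyl)amino]-1-oxo-3-[(triisopropylsilyl)oxy]propan-2-yl}phosphonate (racemic)
Conditions: NaH, THF, 0 °C; then 2, 0 °C → rt
Reagents that add atoms: none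
Why: C-Alkylation of a sodium phosphonoacetamide carbanion with an α-chloro ether, the reaction type by which BOM and SEM chlorides are attached to stabilised carbanions, should install the future bridging CH2 directly as its TIPS ether, and the racemic centre created disappears in step 2.

**Step 2**
Reactants: 3 phosphonate from step 1; 4 methacrolein
Product: 5 (2E)-N-methoxy-N,4-dimethyl-2-{[(triisopropylsilyl)oxy]methyl}penta-2,4-dienamide
Conditions: NaH, THF, 0 °C; then 4, 0 °C → rt; chromatography
Reagents that add atoms: none
Why: Horner–Wadsworth–Emmons olefination with an α-branched, amide-stabilised phosphonate adds reversibly to the enal and should therefore collapse mainly to the 2E diene with the carbonyl group trans to the isopropenyl group, and chromatography secures the geometrical purity on which step 4 depends.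

**Step 3**
Reactants: 5 dienyl Weinreb amide; 6 (E)-(2-bromovinyl)trimethylsilane
Product: 8 (1E,4E)-6-methyl-4-{[(triisopropylsilyl)oxy]methyl}-1-(trimethylsilyl)hepta-1,4,6-trien-3-one, via (E)-2-(trimethylsilyl)vinyllithium 7 (not isolated)
Conditions: 6, t-BuLi (2 equiv), Et2O, −78 °C; then 5, −78 → −30 °C
Reagents that add atoms: none
Why: Bromine–lithium exchange proceeds with retention of the E geometry and the Weinreb ketone synthesis stops after one 1,2-addition, so the cross-conjugated trienone should form without over-addition or conjugate attack.

**Step 4**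
Reactants: 8 trienone
Product: 10 (4R,5R)-4-(prop-1-en-2-yl)-5-{[(triisopropylsilyl)oxy]methyl}cyclopent-2-en-1-one, via cyclopentadienol 9 (not isolated)
Conditions: Zn(OTf)2 (10 mol %), STRIP [6,6'-bis(2,4,6-triisopropylphenyl)-SPINOL phosphoric acid] (12 mol %, antipode chosen for the 4R configuration of 10), PhOH (1.1 equiv), ClCH2CH2Cl, 40 °C
Reagents that add atoms: none
Why: Zn(OTf)2 and the chiral phosphoric acid bind the carbonyl oxygen of 8 and generate a 3-oxypentadienyl cation, which closes by a thermally allowed conrotatory 4π electrocyclisation between the silyl-bearing terminus C1 and the isopropenyl-bearing carbon C5; the C–Si bond stabilises the adjacent end of the resulting oxyallyl cation, phenol takes the silyl group so that the alkene ends up on the unsubstituted edge, and cyclopentadienol 9 is protonated at its α-carbon. The closest known reaction type is the silicon-directed Nazarov cyclisation of β-silyl divinyl ketones, including its catalytic enantioselective form with a Lewis acid and a chiral Brønsted acid; what is new here is only the alkenyl substituent on the β-carbon. The single ring formed, the cyclopentenone, is closed in the 4π-conrotatory electrocyclic mode through the C1–C5 bond. C4 of 10 is controlled by the sense of conrotation, which the chiral phosphate held at the carbonyl oxygen selects and which the pure 4E geometry translates into the R configuration, while the silyl-bearing carbon loses its stereochemical information on desilylation. C5 is controlled by protonation of 9 and, since it stays enolisable in the acidic medium, by equilibration to the more stable arrangement trans to the isopropenyl group. The step needs bond formation at the inner β-carbon and not at the terminus of the diene arm: the 4E geometry keeps that terminus remote from C1 and from the carbonyl carbon, which bars seven-ring, iso-Nazarov and oxa-6π closures, the α-CH2OTIPS group favours the U-shaped conformer required for C1–C5 overlap, and the weakly acidic catalyst pair should leave the 1,1-disubstituted alkene unprotonated.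

**Step 5**
Reactants: 10 cyclopentenone
Product: 11 (2R,3R)-3-(prop-1-en-2-yl)-2-{[(triisopropylsilyl)oxy]methyl}cyclopentan-1-one
Conditions: [(Ph3P)CuH]6 (3 mol %), MeSiH(OEt)2, t-BuOH, toluene, 0 °C → rt
Reagents that add atoms: none
Why: Copper hydride conjugate reduction transfers hydride only to the β-carbon of the enone, ignores the isolated 1,1-disubstituted alkene and the silyl ether, and the copper enolate, which lies on the CH2 side of the carbonyl group, is protonated by t-BuOH, so both stereocentres stay untouched.

**Step 6**
Reactants: 11 cyclopentanone
Product: 12 (1R,2R,3R)-1-methyl-3-(prop-1-en-2-yl)-2-{[(triisopropylsilyl)oxy]methyl}cyclopentan-1-ol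
Conditions: CeCl3 (anhydrous), MeLi, THF, −78 °C; then 11, −78 °C
Reagents that add atoms: methyllithium (used as MeCeCl2), [Li]C
Why: Organocerium 1,2-addition is nucleophilic but barely basic, which suppresses enolisation and β-elimination of the silyloxy group, and the methyl group should approach the carbonyl face anti to the bulky neighbouring CH2OTIPS group, as nucleophiles do with 2,3-trans-disubstituted cyclopentanones, setting C1 as R with OH cis to the side chain.

**Step 7**
Reactants: 12 silyl ether
Product: 13 (1R,2R,3R)-2-(hydroxymethyl)-1-methyl-3-(prop-1-en-2-yl)cyclopentan-1-ol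
Conditions: TBAF, THF, 0 °C → rt
Reagents that add atoms: none
Why: Fluoride-mediated cleavage of the silicon–oxygen bond frees the primary alcohol and affects neither the tertiary alcohol nor the alkene.

**Step 8**
Reactants: 13 diol
Product: 14 (1S,2R,5R)-2-hydroxy-2-methyl-5-(prop-1-en-2-yl)cyclopentane-1-carbaldehyde
Conditions: TEMPO (10 mol %), PhI(OAc)2, CH2Cl2, rt
Reagents that add atoms: none
Why: Oxoammonium (TEMPO) oxidation with PhI(OAc)2 as the terminal oxidant converts the primary alcohol into the aldehyde, cannot oxidise the tertiary alcohol, spares the alkene and is mild enough for a β-hydroxy aldehyde, which is used without storage.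

**Step 9**
Reactants: 15 2-methylphloroglucinol
Product: 16 2-methyl-1-(2,4,6-trihydroxy-3-methylphenyl)propan-1-one
Conditions: isobutyryl chloride, AlCl3, CH2Cl2–MeNO2, 0 → 40 °C
Reagents that add atoms: isobutyryl chloride, CC(C)C(=O)Cl
Why: Friedel–Crafts acylation of the strongly activated ring, whose two free positions are equivalent by symmetry, should stop at the mono-ketone because the hydrogen-bonded acyl group deactivates the product.

**Step 10**
Reactants: 14 β-hydroxy aldehyde; 16 acylphloroglucinol
Product: 18 1-(2,4,6-trihydroxy-3-{[(1S,2R,5R)-2-hydroxy-2-methyl-5-(prop-1-en-2-yl)cyclopentyl]methyl}-5-methylphenyl)-2-methylpropan-1-one, via ortho-quinone methide 17 (not isolated)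
Conditions: L-proline (20 mol %), Hantzsch ester (1.2 equiv), EtOH, rt
Reagents that add atoms: none
Why: Three-component reductive alkylation: amine-catalysed Knoevenagel-type condensation of the aldehyde at the only free ring carbon of 16 gives ortho-quinone methide 17, which the Hantzsch ester reduces at the exocyclic carbon with rearomatisation faster than it can tautomerise, no stereocentre being formed and the ring CH next to the bridge keeping its thermodynamically preferred trans arrangement.

**Step 11**
Reactants: 19 3-methylbut-2-en-1-ol (prenol)
Product: 20 methyl 3-methylbut-2-en-1-yl carbonate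
Conditions: ClCO2Me, pyridine, CH2Cl2, 0 °C
Reagents that add atoms: methyl chloroformate, COC(=O)Cl
Why: Acylation of a primary allylic alcohol with a chloroformate in the presence of pyridine is a standard carbonate synthesis.

**Step 12**
Reactants: 18 fully substituted acylphloroglucinol; 20 prenyl methyl carbonate
Product: 21 (6R)-3,5-dihydroxy-4-{[(1S,2R,5R)-2-hydroxy-2-methyl-5-(prop-1-en-2-yl)cyclopentyl]methyl}-6-methyl-6-(3-methylbut-2-en-1-yl)-2-(2-methylpropanoyl)cyclohexa-2,4-dien-1-one (target)
Conditions: Pd2(dba)3·CHCl3 (2.5 mol %), trans-DACH-phenyl bis(2-diphenylphosphinobenzamide) ligand (7.5 mol %, enantiomer chosen for the required C6 configuration), 20 (1.05 equiv), CH2Cl2, 0 °C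
Reagents that add atoms: none
Why: Proposed new method: Pd(0) ionises 20 to a π-prenyl complex with loss of CO2 and the methoxide released deprotonates 18, whose ambident phenolate should attack the unsubstituted allyl terminus through the methyl-bearing ring carbon, the less hindered of the two alkyl-bearing carbons, while O-allylation stays reversible under Pd(0), and the chiral ligand pocket selects the face of the flat nucleophile so that C6 is set as R independently of the remote cyclopentane centres; the closest known reaction types are the Pd-catalysed asymmetric allylic dearomatisation of substituted naphthols and phenols, the Pd-catalysed enantioselective linear prenylation of oxindoles (Tsuji–Trost type), and the non-asymmetric dearomative prenylation of acylphloroglucinols.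

**Compound list**
1 | diethyl {2-[methoxy(methyl)amino]-2-oxoethyl}phosphonate | CCOP(=O)(CC(=O)N(C)OC)OCC | starting material
2 | (triisopropylsiloxy)methyl chloride | ClCO[Si](C(C)C)(C(C)C)C(C)C | starting material
3 | diethyl {1-[methoxy(methyl)amino]-1-oxo-3-[(triisopropylsilyl)oxy]propan-2-yl}phosphonate (racemic) | CCOP(=O)(OCC)C(CO[Si](C(C)C)(C(C)C)C(C)C)C(=O)N(C)OC | intermediate
4 | methacrolein | C=C(C)C=O | starting material
5 | (2E)-N-methoxy-N,4-dimethyl-2-{[(triisopropylsilyl)oxy]methyl}penta-2,4-dienamide | CON(C)C(=O)/C(CO[Si](C(C)C)(C(C)C)C(C)C)=C/C(C)=C | intermediate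
6 | (E)-(2-bromovinyl)trimethylsilane | C[Si](C)(C)/C=C/Br | starting material
7 | (E)-2-(trimethylsilyl)vinyllithium | C[Si](C)(C)/C=C/[Li] | intermediate
8 | (1E,4E)-6-methyl-4-{[(triisopropylsilyl)oxy]methyl}-1-(trimethylsilyl)hepta-1,4,6-trien-3-one | C[Si](C)(C)/C=C/C(=O)/C(CO[Si](C(C)C)(C(C)C)C(C)C)=C/C(C)=C | intermediate
9 | (3S)-3-(prop-1-en-2-yl)-2-{[(triisopropylsilyl)oxy]methyl}cyclopenta-1,4-dien-1-ol | C=C(C)[C@@H]1C=CC(O)=C1CO[Si](C(C)C)(C(C)C)C(C)C | intermediate
10 | (4R,5R)-4-(prop-1-en-2-yl)-5-{[(triisopropylsilyl)oxy]methyl}cyclopent-2-en-1-one | C=C(C)[C@@H]1C=CC(=O)[C@H]1CO[Si](C(C)C)(C(C)C)C(C)C | intermediate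
11 | (2R,3R)-3-(prop-1-en-2-yl)-2-{[(triisopropylsilyl)oxy]methyl}cyclopentan-1-one | C=C(C)[C@@H]1CCC(=O)[C@H]1CO[Si](C(C)C)(C(C)C)C(C)C | intermediate
12 | (1R,2R,3R)-1-methyl-3-(prop-1-en-2-yl)-2-{[(triisopropylsilyl)oxy]methyl}cyclopentan-1-ol | C=C(C)[C@@H]1CC[C@@](C)(O)[C@H]1CO[Si](C(C)C)(C(C)C)C(C)C | intermediate
13 | (1R,2R,3R)-2-(hydroxymethyl)-1-methyl-3-(prop-1-en-2-yl)cyclopentan-1-ol | C=C(C)[C@@H]1CC[C@@](C)(O)[C@H]1CO | intermediate
14 | (1S,2R,5R)-2-hydroxy-2-methyl-5-(prop-1-en-2-yl)cyclopentane-1-carbaldehyde | C=C(C)[C@@H]1CC[C@@](C)(O)[C@H]1C=O | intermediate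
15 | 2-methylphloroglucinol | Cc1c(O)cc(O)cc1O | starting material
16 | 2-methyl-1-(2,4,6-trihydroxy-3-methylphenyl)propan-1-one | CC(C)C(=O)c1c(O)cc(O)c(C)c1O | intermediate
17 | 3,5-dihydroxy-6-{[(1S,2R,5R)-2-hydroxy-2-methyl-5-(prop-1-en-2-yl)cyclopentyl]methylidene}-2-methyl-4-(2-methylpropanoyl)cyclohexa-2,4-dien-1-one (exocyclic alkene geometry undefined) | C=C(C)[C@@H]1CC[C@@](C)(O)[C@H]1C=C1C(=O)C(C)=C(O)C(C(=O)C(C)C)=C1O | intermediate
18 | 1-(2,4,6-trihydroxy-3-{[(1S,2R,5R)-2-hydroxy-2-methyl-5-(prop-1-en-2-yl)cyclopentyl]methyl}-5-methylphenyl)-2-methylpropan-1-one | C=C(C)[C@@H]1CC[C@@](C)(O)[C@H]1Cc1c(O)c(C)c(O)c(C(=O)C(C)C)c1O | intermediate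
19 | 3-methylbut-2-en-1-ol | CC(C)=CCO | starting material
20 | methyl 3-methylbut-2-en-1-yl carbonate | COC(=O)OCC=C(C)C | intermediate
21 | (6R)-3,5-dihydroxy-4-{[(1S,2R,5R)-2-hydroxy-2-methyl-5-(prop-1-en-2-yl)cyclopentyl]methyl}-6-methyl-6-(3-methylbut-2-en-1-yl)-2-(2-methylpropanoyl)cyclohexa-2,4-dien-1-one | C=C(C)[C@@H]1CC[C@@](C)(O)[C@H]1CC1=C(O)[C@@](C)(CC=C(C)C)C(=O)C(C(=O)C(C)C)=C1O | target

**Step count**
Total steps: 12. Longest linear sequence: 10 (steps 1–8, 10, 12).

**Steps most likely to fail**

Step 12. The chiral pocket may discriminate poorly between the faces of the flat, heavily substituted phenolate. Alkylation may also drift to the ring carbon that bears the cyclopentylmethyl group, to oxygen or to the substituted allyl terminus, and a second alkylation may follow. The fallback uses known chemistry, sets out from 18 and comes back at 21. Catalyst control is given up. Alkylative dearomatisation with prenyl bromide and aqueous KOH at 0 °C is the standard entry to gem-dialkylated acylphloroglucinols. It is expected to give 21 together with the (6S)-epimer of the target F1. The cyclopentane centres make the two products diastereomers, so they can be separated by chromatography, with preparative HPLC if needed.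

Step 4. Delocalisation of the charge into the diene arm may make the closure sluggish, so that acid-induced isomerisation or oligomerisation of the diene competes. The catalyst may also fail to distinguish the two senses of conrotation. The fallback sets out from 8 and comes back at 10, and it separates ring closure from stereocontrol. Stoichiometric FeCl3 in CH2Cl2 at −30 °C is the classical achiral promoter for β-silyl divinyl ketones and should close the ring quickly at low temperature. It should deliver the trans-enone as a racemate, that is 10 along with its mirror image (4S,5S)-4-(prop-1-en-2-yl)-5-{[(triisopropylsilyl)oxy]methyl}cyclopent-2-en-1-one F2. Resolution by preparative chromatography on a chiral stationary phase then returns 10.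

Step 10. Amine catalysis may trigger retro-aldol opening or dehydration of the β-hydroxy aldehyde. The hindered α-branched aldehyde may condense too slowly with the moderately nucleophilic acylphloroglucinol, or the quinone methide may tautomerise before hydride transfer. The fallback sets out from 11 and comes back at 18, and it forms the aryl–CH2 bond by conjugate addition before the carbinol exists.
- Buffered TBAF/AcOH frees (2R,3R)-2-(hydroxymethyl)-3-(prop-1-en-2-yl)cyclopentan-1-one F3.
- MsCl/Et3N converts F3 into the primary mesylate F4, which eliminates in the same flask to (3S)-2-methylidene-3-(prop-1-en-2-yl)cyclopentan-1-one F5.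
- Michael addition of 16 through its free ring carbon (catalytic Et3N, THF), followed by protonation to the trans isomer, gives the (2S,3R)-configured aryl-methyl cyclopentanone F6.
- Excess MeCeCl2 at −78 °C first forms the phenolates, which shield the aryl ketone. It then adds methyl to the ring ketone anti to the CH2Ar group and gives 18.

**Further compounds**
F1 | step 12 | (6S)-epimer of 21 | C=C(C)[C@@H]1CC[C@@](C)(O)[C@H]1CC1=C(O)[C@](C)(CC=C(C)C)C(=O)C(C(=O)C(C)C)=C1O
F2 | step 4 | (4S,5S)-4-(prop-1-en-2-yl)-5-{[(triisopropylsilyl)oxy]methyl}cyclopent-2-en-1-one | C=C(C)[C@H]1C=CC(=O)[C@@H]1CO[Si](C(C)C)(C(C)C)C(C)C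
F3 | step 10 | (2R,3R)-2-(hydroxymethyl)-3-(prop-1-en-2-yl)cyclopentan-1-one | C=C(C)[C@@H]1CCC(=O)[C@H]1CO
F4 | step 10 | [(1R,2R)-5-oxo-2-(prop-1-en-2-yl)cyclopentyl]methyl methanesulfonate | C=C(C)[C@@H]1CCC(=O)[C@H]1COS(C)(=O)=O
F5 | step 10 | (3S)-2-methylidene-3-(prop-1-en-2-yl)cyclopentan-1-one | C=C(C)[C@@H]1CCC(=O)C1=C
F6 | step 10 | (2S,3R)-3-(prop-1-en-2-yl)-2-{[2,4,6-trihydroxy-3-methyl-5-(2-methylpropanoyl)phenyl]methyl}cyclopentan-1-one | C=C(C)[C@@H]1CCC(=O)[C@H]1Cc1c(O)c(C)c(O)c(C(=O)C(C)C)c1O
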